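**Retrosynthetic overview**
1. Last bond: the C10–O ester (Yamaguchi) joins a tricyclic allylic alcohol to (Z)-16-PMBO-hexadec-9-enoic acid, itself made by a Z-selective Wittig reaction. CHO, CO2H and the ω-OH are unmasked afterwards.
2. Ring C is formed last. C9–C10 comes from an intramolecular aldol of a diquinane keto aldehyde. β-Diketone → vinylogous triflate → Pd carbonylation brings in C15, and a 1,2-reduction sets C10.
3. C12 and C2: hydroxymethylation of the C2 enol triflate, then hydrogenation directed by the angular CH2OH (C10).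
4. Ring B: Wolff ring contraction of a 4,4-dimethyl-cis-hydrindan-5-one. C6 migrates to C7 and the carbonyl carbon is extruded as C8.
5. Key C–C bond: intermolecular Michael addition of 2-allylcyclopentane-1,3-dione (ring A) to methyl vinyl ketone gives C1–C11 and the quaternary C1. A proline-catalysed desymmetrising aldol follows. Ring order: A → six-membered ring → contracted to B → C.

Convention (cedrane numbering of the core, used throughout): C1 quaternary spiro carbon; C2 CH bearing C12 (CHO); C3/C4 CH2; C5 ring-fusion CH; C6 CMe2; C7 bridgehead CH; C8 carbon bearing C15 (CO2H); C9 vinylic CH; C10 CH–O; C11 CH2 bridge.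

**Step 1**
Reactants: 1 cyclopentane-1,3-dione; 2 allyl acetate
Product: 3 2-allylcyclopentane-1,3-dione
Conditions: Pd(PPh3)4 (2 mol %), THF, 50 °C (1.3 equiv of 1)
Reagents that add atoms: none
Why: Tsuji–Trost allylation: the acidic, soft 1,3-dione is C-allylated by the π-allylpalladium complex under neutral conditions, and the excess of 1 keeps diallylation low.

**Step 2**
Reactants: 3 2-allylcyclopentane-1,3-dione; 4 methyl vinyl ketone
Product: 5 2-allyl-2-(3-oxobutyl)cyclopentane-1,3-dione
Conditions: AcOH (cat.), H2O, 75 °C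
Reagents that add atoms: none
Why: Intermolecular Michael addition (the fragment-joining key step): the enolised 2-substituted 1,3-dione adds 1,4 to the unhindered enone, forms C1–C11 and the still prochiral quaternary C1, and cannot react twice because no acidic C–H is left.

**Step 3**
Reactants: 5 2-allyl-2-(3-oxobutyl)cyclopentane-1,3-dione
Product: 7 (7aS)-7a-allyl-2,3,7,7a-tetrahydro-1H-indene-1,5(6H)-dione, via cis-fused ketol 6 (not isolated)
Conditions: (R)-proline (30 mol %), DMF, rt; then TsOH·H2O (cat.), toluene, 80 °C; recrystallise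
Reagents that add atoms: none
Why: Hajos–Parrish–Eder–Sauer–Wiechert reaction (enamine-catalysed desymmetrising intramolecular aldol, then dehydration): (R)-proline selects one of the two enantiotopic ring carbonyls, in the mirror-image sense of the (S)-proline/(S)-methyl series, and so fixes C1.

**Step 4**
Reactants: 7 (7aS)-7a-allyl-2,3,7,7a-tetrahydro-1H-indene-1,5(6H)-dione
Product: 8 (1R,7aS)-7a-allyl-1-hydroxy-1,2,3,6,7,7a-hexahydro-5H-inden-5-one (C2-OH cis to allyl)
Conditions: NaBH4 (0.3 equiv), EtOH, −20 °C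
Reagents that add atoms: none
Why: Chemoselective borohydride reduction: the saturated cyclopentanone reacts faster than the enone carbonyl and hydride arrives anti to the angular allyl group, so the temporary C2 carbinol is cis to it.

**Step 5**
Reactants: 8 hydroxy enone
Product: 9 1-hydroxy-7a-[(E)-prop-1-enyl]-1,2,3,6,7,7a-hexahydro-5H-inden-5-one (configuration as in 8)
Conditions: RhCl3·3H2O (5 mol %), EtOH, reflux
Reagents that add atoms: none
Why: Rh–H catalysed alkene isomerisation moves the terminal double bond by one position to the more stable (E)-propenyl group, where it stops at the quaternary carbon.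

**Step 6**
Reactants: 9 propenyl hydroxy enone
Product: 11 1-hydroxy-7a-(hydroxymethyl)-1,2,3,6,7,7a-hexahydro-5H-inden-5-one (C2-OH cis to C10H2OH), via hydroxy aldehyde 10 (not isolated)
Conditions: O3, CH2Cl2–MeOH, −78 °C (Sudan III end point); Me2S, → rt, concentrate; NaBH4, MeOH–CH2Cl2, −78 °C
Reagents that add atoms: ozone [O-][O+]=O
Why: Ozonolysis followed by chemoselective aldehyde reduction: ozone attacks the electron-rich propenyl group much faster than the electron-poor enone, and at −78 °C NaBH4 reduces only the aldehyde, so no stereocentre is touched.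

**Step 7**
Reactants: 11 enone diol
Product: 12 isopropylidene acetal (1,3-dioxane across O2 and O10) of 11
Conditions: Me2C(OMe)2, PPTS (cat.), CH2Cl2, rt
Reagents that add atoms: 2,2-dimethoxypropane COC(C)(C)OC
Why: Acid-catalysed transacetalisation: the cis-1,3-diol closes a six-membered acetonide that masks both hydroxyls against base and MeI.

**Step 8**
Reactants: 12 enone acetonide
Product: 13 6,6-dimethyl β,γ-enone acetonide (ketone at the future C8; alkene C4=C5)
Conditions: KOt-Bu (2.4 equiv), MeI (6 equiv), t-BuOH–THF, 0 °C → rt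
Reagents that add atoms: iodomethane CI
Why: Deconjugative α,α-dialkylation of the thermodynamic dienolate (the classical 4,4-dimethylation of a Δ4-3-ketone) places both methyl groups on C6 and shifts the alkene to C4=C5; C6 is not stereogenic.

**Step 9**
Reactants: 13 dimethyl enone acetonide
Product: 14 6,6-dimethyl β,γ-enone diol
Conditions: AcOH–H2O 4:1, 40 °C
Reagents that add atoms: none
Why: Mild acetal hydrolysis; the β,γ-enone cannot reconjugate because C6 is quaternary.

**Step 10**
Reactants: 14 dimethyl enone diol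
Product: 15 cis-hydrindanone diol (H5 cis to C10H2OH)
Conditions: H2 (4 atm), [Ir(cod)(PCy3)(py)]PF6 (5 mol %), CH2Cl2, rt
Reagents that add atoms: none
Why: Hydroxyl-directed homogeneous hydrogenation (Crabtree catalyst): both homoallylic OH groups lie on the face of the angular CH2OH, bind iridium and deliver H2 to that face of the hindered alkene, so H5 ends cis to C10.

**Step 11**
Reactants: 15 cis-hydrindanone diol
Product: 16 C10-O-TBS ether of 15 (C2-OH free)
Conditions: TBSCl (1.05 equiv), imidazole, CH2Cl2, 0 °C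
Reagents that add atoms: tert-butyldimethylsilyl chloride CC(C)(C)[Si](C)(C)Cl
Why: Selective silylation: the primary hydroxyl reacts much faster than the secondary hydroxyl next to the quaternary carbon.

**Step 12**
Reactants: 16 silyl ether ketone
Product: 18 α-diazo ketone (diazo group on C7), via trifluoroacetyl ketone 17 (not isolated)
Conditions: LiHMDS (2.3 equiv), THF, −78 °C; CF3CO2CH2CF3; then MsN3, Et3N, H2O, MeCN, rt
Reagents that add atoms: methanesulfonyl azide CS(=O)(=O)N=[N+]=[N-]; 2,2,2-trifluoroethyl trifluoroacetate FC(F)(F)COC(=O)C(F)(F)F (atoms stay only in 17)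
Why: Detrifluoroacetylative diazo transfer (Regitz–Danheiser): C7 is the only enolisable position because C6 is quaternary, so acylation and diazo transfer are regiospecific, and any O-trifluoroacetate at C2 is hydrolysed in the aqueous second stage.

**Step 13**
Reactants: 18 α-diazo ketone
Product: 20 cis-diquinane Weinreb amide alcohol (C7 epimers; the epimer cis to C10 is drawn), via ketene 19 (not isolated)
Conditions: hν (365 nm), MeNH(OMe) (5 equiv), THF, 0 °C
Reagents that add atoms: N,O-dimethylhydroxylamine CNOC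
Why: Photochemical Wolff rearrangement of an s-cis-locked cyclic diazo ketone: C6 migrates to C7 with loss of N2 (ring contraction to ring B) and the amine traps the ketene; C7 forms as an epimer mixture that is corrected in step 22.

**Step 14**
Reactants: 20 Weinreb amide alcohol
Product: 21 diquinane C2 ketone
Conditions: DMP, CH2Cl2, rt
Reagents that add atoms: none
Why: Dess–Martin oxidation of the only free alcohol under conditions that leave the silyl ether and the amide untouched.

**Step 15**
Reactants: 21 diquinane C2 ketone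
Product: 22 C2 enol triflate (C2=C3)
Conditions: KHMDS, THF, −78 °C; PhNTf2
Reagents that add atoms: N-phenylbis(trifluoromethanesulfonimide) FC(F)(F)S(=O)(=O)N(c1ccccc1)S(=O)(=O)C(F)(F)F
Why: Kinetic enolate O-triflation: C3 is the only α-position of the ketone (C1 is quaternary), and the ketone is far more acidic than the amide α-C–H.

**Step 16**
Reactants: 22 C2 enol triflate
Product: 23 allylic alcohol (C12H2OH on C2=C3)
Conditions: Bu3SnCH2OH, Pd(PPh3)4 (5 mol %), LiCl (3 equiv), 1,4-dioxane, 100 °C
Reagents that add atoms: (tributylstannyl)methanol CCCC[Sn](CCCC)(CCCC)CO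
Why: Stille cross-coupling: the hydroxymethyl group is transferred selectively from tin to the alkenylpalladium species formed from the triflate, which brings in C12.

**Step 17**
Reactants: 23 allylic alcohol
Product: 24 C12-O-TBDPS C10-O-TBS bis-silyl ether
Conditions: TBDPSCl, imidazole, DMF, rt
Reagents that add atoms: tert-butyldiphenylsilyl chloride CC(C)(C)[Si](Cl)(c1ccccc1)c1ccccc1
Why: Standard silylation of the only free, primary allylic alcohol.

**Step 18**
Reactants: 24 bis-silyl ether
Product: 25 homoallylic alcohol (C10-OH free; C12-O-TBDPS kept)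
Conditions: CSA (10 mol %), MeOH–CH2Cl2 1:1, 0 °C
Reagents that add atoms: none
Why: Selective acid-catalysed desilylation: a primary TBS ether is solvolysed about two orders of magnitude faster than a TBDPS ether.

**Step 19**
Reactants: 25 homoallylic alcohol
Product: 26 saturated diquinane (C12 arm on C2 trans to C10 and cis to C11/C6)
Conditions: H2 (4 atm), [Ir(cod)(PCy3)(py)]PF6 (8 mol %), CH2Cl2, rt
Reagents that add atoms: none
Why: Hydroxyl-directed hydrogenation (Crabtree catalyst): the angular CH2OH is homoallylic to C2=C3 and stands on the convex face, so H is delivered to C2 syn to C10 and the C12 arm is pushed to the opposite face as in the target.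

**Step 20**
Reactants: 26 saturated Weinreb amide
Product: 27 hydroxy methyl ketone (acetyl on C7)
Conditions: MeMgBr (3.5 equiv), THF, 0 °C → rt
Reagents that add atoms: methylmagnesium bromide C[Mg]Br
Why: Weinreb ketone synthesis: the chelated tetrahedral intermediate prevents over-addition and one further equivalent only deprotonates the alcohol; this brings in C9.

**Step 21**
Reactants: 27 hydroxy methyl ketone
Product: 28 keto aldehyde (C10 formyl on C1; acetyl on C7)
Conditions: DMP, CH2Cl2, 0 °C → rt
Reagents that add atoms: none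
Why: Dess–Martin oxidation of the neopentyl primary alcohol stops cleanly at the non-enolisable aldehyde.

**Step 22**
Reactants: 28 keto aldehyde
Product: 29 tricyclic ketol (C8 ketone; C10 carbinol as epimer mixture)
Conditions: K2CO3 (0.3 equiv), MeOH, 0 °C → rt
Reagents that add atoms: none
Why: Intramolecular aldol addition (6-enolendo-exo-trig) of the methyl ketone enolate (C9) to the aldehyde (C10) closes ring C; base equilibrates C7 and only the epimer with acetyl cis to formyl can cyclise, which fixes C7, while the C10 mixture is erased in step 23.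

**Step 23**
Reactants: 29 tricyclic ketol
Product: 30 tricyclic β-diketone (C8 and C10 ketones)
Conditions: DMP, CH2Cl2, rt
Reagents that add atoms: none
Why: Dess–Martin oxidation converts both carbinol epimers into one β-diketone without retro-aldol cleavage.

**Step 24**
Reactants: 30 tricyclic β-diketone
Product: 31 vinylogous triflate (C10 ketone; C9=C8–OTf)
Conditions: Tf2O (1.1 equiv), Et3N, CH2Cl2, −78 °C
Reagents that add atoms: trifluoromethanesulfonic anhydride FC(F)(F)S(=O)(=O)OS(=O)(=O)C(F)(F)F
Why: O-sulfonylation of the enolised β-diketone: O8 is flanked only by the bridgehead C7–H whereas O10 is screened by quaternary C1 and ring A, matching 4,4-disubstituted cyclohexane-1,3-diones, which are O-functionalised at the remote carbonyl.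

**Step 25**
Reactants: 31 vinylogous triflate
Product: 32 enone 2-(trimethylsilyl)ethyl ester (C15 installed)
Conditions: CO (1 atm), Pd(OAc)2 (5 mol %), dppf (10 mol %), TMSCH2CH2OH (5 equiv), i-Pr2NEt, DMF, 60 °C
Reagents that add atoms: carbon monoxide [C-]#[O+]; 2-(trimethylsilyl)ethanol C[Si](C)(C)CCO
Why: Pd-catalysed alkoxycarbonylation of the alkenyl triflate (oxidative addition, CO insertion, alcoholysis) installs C15 directly as a fluoride-labile ester.

**Step 26**
Reactants: 32 enone TMSE ester
Product: 33 allylic alcohol (C10-OH pointing towards the C5–C6 bridge as in the target)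
Conditions: NaBH4, CeCl3·7H2O, MeOH, −78 °C
Reagents that add atoms: none
Why: Luche 1,2-reduction: hydride attacks the bicyclo[3.2.1]octenone carbonyl from the face of the one-carbon bridge (C11), because the opposite face is blocked by C5–H and the endo methyl on C6, and this sets C10.

**Step 27**
Reactants: 34 methyl oleate
Product: 35 methyl 9-oxononanoate
Conditions: O3, CH2Cl2, −78 °C; Me2S, → rt
Reagents that add atoms: ozone [O-][O+]=O
Why: Ozonolysis with reductive work-up cleaves the single alkene, and the aldehyde ester is separated from nonanal by distillation.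

**Step 28**
Reactants: 36 heptane-1,7-diol
Product: 37 7-[(4-methoxybenzyl)oxy]heptan-1-ol
Conditions: NaH (1.0 equiv), PMBCl (1.0 equiv), TBAI (cat.), THF–DMF, 0 °C → rt (3 equiv of 36)
Reagents that add atoms: 4-methoxybenzyl chloride COc1ccc(CCl)cc1
Why: Williamson ether synthesis; the excess of cheap diol makes mono-protection dominant.

**Step 29**
Reactants: 37 mono-PMB diol
Product: 38 1-{[(7-iodoheptyl)oxy]methyl}-4-methoxybenzene
Conditions: I2, PPh3, imidazole, CH2Cl2, 0 °C
Reagents that add atoms: iodine II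
Why: Appel-type (Garegg–Samuelsson) iodination: SN2 displacement of the alkoxyphosphonium ion at an unhindered primary carbon.

**Step 30**
Reactants: 38 primary iodide
Product: 39 {7-[(4-methoxybenzyl)oxy]heptyl}triphenylphosphonium iodide
Conditions: PPh3, MeCN, reflux
Reagents that add atoms: triphenylphosphine c1ccc(cc1)P(c1ccccc1)c1ccccc1
Why: SN2 quaternisation of triphenylphosphine by a primary iodide.

**Step 31**
Reactants: 39 phosphonium iodide; 35 methyl 9-oxononanoate
Product: 41 methyl (Z)-16-[(4-methoxybenzyl)oxy]hexadec-9-enoate, via phosphorus ylide 40 (not isolated)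
Conditions: NaHMDS, THF, −78 °C; then 35, −78 °C → rt
Reagents that add atoms: none
Why: Wittig olefination: a non-stabilised ylide under lithium-free conditions gives the cis-oxaphosphetane kinetically and hence the (Z)-alkene.

**Step 32**
Reactants: 41 methyl ester
Product: 42 (Z)-16-[(4-methoxybenzyl)oxy]hexadec-9-enoic acid
Conditions: LiOH, THF–MeOH–H2O, rt; then 1 M HCl
Reagents that add atoms: lithium hydroxide [Li+].[OH-]
Why: Saponification of an unhindered methyl ester; the PMB ether and the Z-alkene are inert.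

**Step 33**
Reactants: 42 protected hydroxy acid; 33 allylic alcohol
Product: 44 fully protected C10 ester, via mixed anhydride 43 (not isolated)
Conditions: 2,4,6-Cl3C6H2COCl, Et3N, toluene, rt; then 33, DMAP, 40 °C
Reagents that add atoms: 2,4,6-trichlorobenzoyl chloride O=C(Cl)c1c(Cl)cc(Cl)cc1Cl (atoms stay only in 43)
Why: Yamaguchi esterification: DMAP attacks the aliphatic carbonyl of the mixed anhydride, and the acylpyridinium ion acylates even the hindered secondary alcohol with retention at C10.

**Step 34**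
Reactants: 44 fully protected ester
Product: 45 hydroxy acid (C12H2OH and C15O2H free; PMB kept)
Conditions: TBAF, AcOH (1:1), THF, rt → 40 °C
Reagents that add atoms: none
Why: Fluoride-induced desilylation and β-silyl fragmentation of the TMSE ester occur in one operation, and the acetic acid buffer prevents alkoxide-mediated acyl migration or ester cleavage.

**Step 35**
Reactants: 45 hydroxy acid
Product: 46 aldehyde acid PMB ether
Conditions: DMP, CH2Cl2, 0 °C
Reagents that add atoms: none
Why: Dess–Martin oxidation of the only free alcohol stops at the aldehyde, tolerates the free acid and is non-basic, so C2 is not epimerised.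

**Step 36**
Reactants: 46 aldehyde acid PMB ether
Product: 47 target CNP0214056.2
Conditions: DDQ, CH2Cl2–pH 7 buffer, 0 °C
Reagents that add atoms: none
Why: Oxidative PMB cleavage with DDQ acts only on the electron-rich benzyl ether under buffered neutral conditions, leaving the aldehyde, acid, ester and both alkenes intact.

**Compound list**
1 | cyclopentane-1,3-dione | O=C1CCC(=O)C1 | starting material
2 | allyl acetate | CC(=O)OCC=C | starting material
3 | 2-allylcyclopentane-1,3-dione | C=CCC1C(=O)CCC1=O | intermediate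
4 | methyl vinyl ketone | CC(=O)C=C | starting material
5 | 2-allyl-2-(3-oxobutyl)cyclopentane-1,3-dione | C=CCC1(CCC(C)=O)C(=O)CCC1=O | intermediate
6 | cis-fused ketol (7a-allyl-3a-hydroxyhexahydroindene-1,5-dione; OH cis to allyl) | O=C1CC[C@@]2(CC=C)C(=O)CC[C@@]2(O)C1 | intermediate
7 | (7aS)-7a-allyl-2,3,7,7a-tetrahydro-1H-indene-1,5(6H)-dione | O=C1CC[C@@]2(CC=C)C(=O)CCC2=C1 | intermediate
8 | (1R,7aS)-7a-allyl-1-hydroxy-1,2,3,6,7,7a-hexahydro-5H-inden-5-one | O=C1CC[C@@]2(CC=C)[C@H](O)CCC2=C1 | intermediate
9 | (E)-propenyl hydroxy enone | O=C1CC[C@@]2(/C=C/C)[C@H](O)CCC2=C1 | intermediate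
10 | hydroxy aldehyde (C10 formyl) | O=C1CC[C@@]2(C=O)[C@H](O)CCC2=C1 | intermediate
11 | enone diol | O=C1CC[C@@]2(CO)[C@H](O)CCC2=C1 | intermediate
12 | enone acetonide | O=C1CC[C@@]2(COC(C)(C)O3)[C@H]3CCC2=C1 | intermediate
13 | 6,6-dimethyl β,γ-enone acetonide | CC1(C)C(=O)CC[C@@]2(COC(C)(C)O3)[C@H]3CC=C12 | intermediate
14 | 6,6-dimethyl β,γ-enone diol | CC1(C)C(=O)CC[C@@]2(CO)[C@H](O)CC=C12 | intermediate
15 | cis-hydrindanone diol | CC1(C)C(=O)CC[C@@]2(CO)[C@H](O)CC[C@@H]12 | intermediate
16 | C10-O-TBS cis-hydrindanone | CC1(C)C(=O)CC[C@@]2(CO[Si](C)(C)C(C)(C)C)[C@H](O)CC[C@@H]12 | intermediate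
17 | 7-trifluoroacetyl ketone | CC1(C)C(=O)C(C(=O)C(F)(F)F)C[C@@]2(CO[Si](C)(C)C(C)(C)C)[C@H](O)CC[C@@H]12 | intermediate
18 | α-diazo ketone | CC1(C)C(=O)C(=[N+]=[N-])C[C@@]2(CO[Si](C)(C)C(C)(C)C)[C@H](O)CC[C@@H]12 | intermediate
19 | ring-contracted ketene | CC1(C)C(=C=O)C[C@@]2(CO[Si](C)(C)C(C)(C)C)[C@H](O)CC[C@@H]12 | intermediate
20 | diquinane Weinreb amide alcohol (C7 epimers; cyclising epimer drawn) | CC1(C)[C@H](C(=O)N(C)OC)C[C@@]2(CO[Si](C)(C)C(C)(C)C)[C@H](O)CC[C@@H]12 | intermediate
21 | diquinane C2 ketone | CC1(C)[C@H](C(=O)N(C)OC)C[C@@]2(CO[Si](C)(C)C(C)(C)C)C(=O)CC[C@@H]12 | intermediate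
22 | C2 enol triflate | CC1(C)[C@H](C(=O)N(C)OC)C[C@@]2(CO[Si](C)(C)C(C)(C)C)C(OS(=O)(=O)C(F)(F)F)=CC[C@@H]12 | intermediate
23 | allylic alcohol (C12 installed) | CC1(C)[C@H](C(=O)N(C)OC)C[C@@]2(CO[Si](C)(C)C(C)(C)C)C(CO)=CC[C@@H]12 | intermediate
24 | bis-silyl ether | CC1(C)[C@H](C(=O)N(C)OC)C[C@@]2(CO[Si](C)(C)C(C)(C)C)C(CO[Si](c3ccccc3)(c3ccccc3)C(C)(C)C)=CC[C@@H]12 | intermediate
25 | homoallylic alcohol | CC1(C)[C@H](C(=O)N(C)OC)C[C@@]2(CO)C(CO[Si](c3ccccc3)(c3ccccc3)C(C)(C)C)=CC[C@@H]12 | intermediate
26 | saturated diquinane Weinreb amide | CC1(C)[C@H](C(=O)N(C)OC)C[C@@]2(CO)[C@@H](CO[Si](c3ccccc3)(c3ccccc3)C(C)(C)C)CC[C@@H]12 | intermediate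
27 | hydroxy methyl ketone | CC1(C)[C@H](C(C)=O)C[C@@]2(CO)[C@@H](CO[Si](c3ccccc3)(c3ccccc3)C(C)(C)C)CC[C@@H]12 | intermediate
28 | keto aldehyde | CC1(C)[C@H](C(C)=O)C[C@@]2(C=O)[C@@H](CO[Si](c3ccccc3)(c3ccccc3)C(C)(C)C)CC[C@@H]12 | intermediate
29 | tricyclic ketol (C10 epimers) | CC1(C)[C@H]2C[C@@]3(C(O)CC2=O)[C@@H](CO[Si](c4ccccc4)(c4ccccc4)C(C)(C)C)CC[C@@H]13 | intermediate
30 | tricyclic β-diketone | CC1(C)[C@H]2C[C@@]3(C(=O)CC2=O)[C@@H](CO[Si](c4ccccc4)(c4ccccc4)C(C)(C)C)CC[C@@H]13 | intermediate
31 | vinylogous triflate | CC1(C)[C@H]2C[C@@]3(C(=O)C=C2OS(=O)(=O)C(F)(F)F)[C@@H](CO[Si](c4ccccc4)(c4ccccc4)C(C)(C)C)CC[C@@H]13 | intermediate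
32 | enone TMSE ester | CC1(C)[C@H]2C[C@@]3(C(=O)C=C2C(=O)OCC[Si](C)(C)C)[C@@H](CO[Si](c4ccccc4)(c4ccccc4)C(C)(C)C)CC[C@@H]13 | intermediate
33 | tricyclic allylic alcohol | CC1(C)[C@H]2C[C@@]3([C@@H](O)C=C2C(=O)OCC[Si](C)(C)C)[C@@H](CO[Si](c4ccccc4)(c4ccccc4)C(C)(C)C)CC[C@@H]13 | intermediate
34 | methyl oleate | CCCCCCCC/C=C\CCCCCCCC(=O)OC | starting material
35 | methyl 9-oxononanoate | COC(=O)CCCCCCCC=O | intermediate
36 | heptane-1,7-diol | OCCCCCCCO | starting material
37 | 7-[(4-methoxybenzyl)oxy]heptan-1-ol | COc1ccc(COCCCCCCCO)cc1 | intermediate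
38 | 1-{[(7-iodoheptyl)oxy]methyl}-4-methoxybenzene | COc1ccc(COCCCCCCCI)cc1 | intermediate
39 | {7-[(4-methoxybenzyl)oxy]heptyl}triphenylphosphonium iodide | COc1ccc(COCCCCCCC[P+](c2ccccc2)(c2ccccc2)c2ccccc2)cc1.[I-] | intermediate
40 | phosphorus ylide | COc1ccc(COCCCCCCC=P(c2ccccc2)(c2ccccc2)c2ccccc2)cc1 | intermediate
41 | methyl (Z)-16-[(4-methoxybenzyl)oxy]hexadec-9-enoate | COC(=O)CCCCCCC/C=C\CCCCCCOCc1ccc(OC)cc1 | intermediate
42 | (Z)-16-[(4-methoxybenzyl)oxy]hexadec-9-enoic acid | OC(=O)CCCCCCC/C=C\CCCCCCOCc1ccc(OC)cc1 | intermediate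
43 | mixed 2,4,6-trichlorobenzoic anhydride of 42 | O=C(OC(=O)c1c(Cl)cc(Cl)cc1Cl)CCCCCCC/C=C\CCCCCCOCc1ccc(OC)cc1 | intermediate
44 | fully protected C10 ester | CC1(C)[C@H]2C[C@@]3([C@@H](OC(=O)CCCCCCC/C=C\CCCCCCOCc4ccc(OC)cc4)C=C2C(=O)OCC[Si](C)(C)C)[C@@H](CO[Si](c4ccccc4)(c4ccccc4)C(C)(C)C)CC[C@@H]13 | intermediate
45 | hydroxy acid | CC1(C)[C@H]2C[C@@]3([C@@H](OC(=O)CCCCCCC/C=C\CCCCCCOCc4ccc(OC)cc4)C=C2C(=O)O)[C@@H](CO)CC[C@@H]13 | intermediate
46 | aldehyde acid PMB ether | CC1(C)[C@H]2C[C@@]3([C@@H](OC(=O)CCCCCCC/C=C\CCCCCCOCc4ccc(OC)cc4)C=C2C(=O)O)[C@@H](C=O)CC[C@@H]13 | intermediate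
47 | CNP0214056.2 | CC1(C)[C@H]2C[C@@]3([C@@H](OC(=O)CCCCCCC/C=C\CCCCCCO)C=C2C(=O)O)[C@@H](C=O)CC[C@@H]13 | target

**Step count**
Total step count: 36. Longest linear sequence: 30 steps (steps 1–26 and 33–36); steps 27–32 build the side chain separately.

**Three steps most likely to fail**

Step 3 (the enantioselectivity of the desymmetrising aldol may drop with the larger allyl group). The fallback sets out from 5 and replaces catalytic induction by classical resolution. Compound 5 is cyclised without chirality using pyrrolidine/AcOH to give the racemic enedione F1. Selective NaBH4 reduction gives the racemic cis hydroxy enone F2. This is esterified with (S)-O-methylmandelic acid (DCC, DMAP). The diastereomeric esters are separated by chromatography or crystallisation to give the (S)-O-methylmandelate of the desired enantiomer F3. Treatment with LiOH releases the alcohol. The fallback comes back to the route at 8.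

Step 24 (triflation could take place at O10 instead of O8). The fallback sets out from 29 and avoids the β-diketone altogether, so that C8 is the only carbonyl available. The carbinol of 29 is silylated (TESOTf, 2,6-lutidine) to give the ketol TES ether F4. KHMDS/PhNTf2 then gives the enol triflate F5; the enolate can form only towards C9 because C7 is a bridgehead. The same Pd/CO/TMSCH2CH2OH carbonylation gives the silyloxy enoate F6. PPTS/MeOH removes the TES group to give the allylic alcohol epimer mixture F7. DMP oxidation of both epimers comes back to the route at 32.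

Step 26 (hydride might arrive from the other face). The fallback sets out from 32. If reduction gives mainly the 10-epi allylic alcohol F8, the stereocentre is corrected during esterification rather than during reduction. A Mitsunobu reaction of F8 with acid 42 (PPh3, DIAD, toluene, 0 °C) forms the C10–O ester with inversion. It comes back to the route at 44, so step 33 is skipped.

**Further compounds**
F1 | step 3 | racemic 7a-allyl-2,3,7,7a-tetrahydro-1H-indene-1,5(6H)-dione | O=C1CCC2(CC=C)C(=O)CCC2=C1
F2 | step 3 | racemic cis 7a-allyl-1-hydroxy-1,2,3,6,7,7a-hexahydro-5H-inden-5-one | O=C1CCC2(CC=C)C(O)CCC2=C1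
F3 | step 3 | (S)-O-methylmandelate ester of 8 | O=C1CC[C@@]2(CC=C)[C@H](OC(=O)[C@@H](OC)c3ccccc3)CCC2=C1
F4 | step 24 | ketol TES ether | CC1(C)[C@H]2C[C@@]3(C(O[Si](CC)(CC)CC)CC2=O)[C@@H](CO[Si](c4ccccc4)(c4ccccc4)C(C)(C)C)CC[C@@H]13
F5 | step 24 | C8 enol triflate with C10-OTES | CC1(C)[C@H]2C[C@@]3(C(O[Si](CC)(CC)CC)C=C2OS(=O)(=O)C(F)(F)F)[C@@H](CO[Si](c4ccccc4)(c4ccccc4)C(C)(C)C)CC[C@@H]13
F6 | step 24 | C10-OTES enoate TMSE ester | CC1(C)[C@H]2C[C@@]3(C(O[Si](CC)(CC)CC)C=C2C(=O)OCC[Si](C)(C)C)[C@@H](CO[Si](c4ccccc4)(c4ccccc4)C(C)(C)C)CC[C@@H]13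
F7 | step 24 | allylic alcohol epimer mixture at C10 | CC1(C)[C@H]2C[C@@]3(C(O)C=C2C(=O)OCC[Si](C)(C)C)[C@@H](CO[Si](c4ccccc4)(c4ccccc4)C(C)(C)C)CC[C@@H]13
F8 | step 26 | 10-epi allylic alcohol | CC1(C)[C@H]2C[C@@]3([C@H](O)C=C2C(=O)OCC[Si](C)(C)C)[C@@H](CO[Si](c4ccccc4)(c4ccccc4)C(C)(C)C)CC[C@@H]13
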